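## Retrosynthetic overview

- The C3 ester is cut to a decalin alcohol (8,9-diol masked as acetonide) and (R)-4-(angeloyloxy)hex-2-ynoic acid; the Z-alkene comes from a late Lindlar semi-hydrogenation.
- The 8α,9α-diol comes from a Δ9-8-enone: dissolving-metal reduction sets the trans ring fusion, the resulting enolate is hydroxylated at C9, and a bulky hydride gives the axial 8α-OH.
- Key disconnection C7–C(isopropenyl): the α′-carbon of the enone is made electrophilic as an iodane-bound enolonium and joined to an isopropenyl-zinc nucleophile (two natively nucleophilic carbons).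
- Ring B is annulated onto a preformed ring A: cuprate addition / Michael–aldol on (R)-4-silyloxy-2-methylcyclohexenone, whose single stereocentre (C3) controls C4 and C5.
- That enone comes from 3-ethoxy-2-methylcyclohexenone by α′-acetoxylation, lipase resolution and Stork–Danheiser transposition.

Assumption: (R)-pent-1-yn-3-ol, angelic acid and 3-(trimethylsilyl)but-3-en-2-one are bought as catalogue items.

Convention: decalins carry eremophilane numbers (ring A = C1–C5 and C10; ring B = C5–C10; angular methyl on C5, secondary methyl on C4, isopropenyl on C7). β is the face of the angular C5 methyl, α the opposite face.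

## Route

Step 1
Reactants: 1 3-ethoxy-2-methylcyclohex-2-en-1-one
Product: 2 rac-6-acetoxy-3-ethoxy-2-methylcyclohex-2-en-1-one
Conditions: Mn(OAc)3·2H2O (2.5 equiv), benzene, reflux (Dean–Stark)
Reagents that add atoms: manganese triacetate Mn(OAc)3, CC(=O)O[Mn](OC(C)=O)OC(C)=O
Why: The trivalent-manganese enolate of a vinylogous ester forms only on the α′ side and collapses to the α′-acetate (Mn(OAc)3 α′-acetoxylation of enones); the product is racemic.

Step 2
Reactants: 2 rac-6-acetoxy-3-ethoxy-2-methylcyclohex-2-en-1-one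
Product: 3 (R)-3-ethoxy-6-hydroxy-2-methylcyclohex-2-en-1-one
Conditions: Amano lipase PS (Burkholderia cepacia), pH 7 phosphate buffer/DMSO, rt, stopped below 50% conversion; chromatography
Reagents that add atoms: none
Why: Lipase hydrolytic kinetic resolution; by Kazlauskas' rule (carbonyl side large, CH2 side medium) the (R)-acetate is cleaved faster, so the (R)-alcohol is collected and the unreacted (S)-acetate is separated, which sets the future C3 stereocentre.

Step 3
Reactants: 3 (R)-3-ethoxy-6-hydroxy-2-methylcyclohex-2-en-1-one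
Product: 4 (R)-6-(tert-butyldimethylsilyloxy)-3-ethoxy-2-methylcyclohex-2-en-1-one
Conditions: TBSCl, imidazole, DMF, rt
Reagents that add atoms: tert-butyldimethylsilyl chloride (TBSCl), CC(C)(C)[Si](C)(C)Cl
Why: Standard silylation of a secondary alcohol; the stereocentre is not touched.

Step 4
Reactants: 4 (R)-6-(tert-butyldimethylsilyloxy)-3-ethoxy-2-methylcyclohex-2-en-1-one
Product: 6 (R)-4-(tert-butyldimethylsilyloxy)-2-methylcyclohex-2-en-1-one, via allylic alcohol 5 (not isolated)
Conditions: LiAlH4, Et2O, 0 °C; then 1 M HCl, THF, 0 °C, 15 min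
Reagents that add atoms: water, O
Why: Stork–Danheiser 1,3-carbonyl transposition: 1,2-reduction, then acid ionises the 3-ethoxy allylic alcohol and water hydrolyses the enol ether to the transposed enone, leaving the silyloxy stereocentre unchanged at the γ-position.

Step 5
Reactants: 6 (R)-4-(tert-butyldimethylsilyloxy)-2-methylcyclohex-2-en-1-one; 7 3-(trimethylsilyl)but-3-en-2-one
Product: 11 (4aR,5R,6R)-6-(tert-butyldimethylsilyloxy)-4a,5-dimethyl-4,4a,5,6,7,8-hexahydronaphthalen-2(3H)-one, via lithium enolate 8 (not isolated), via silyl diketone 9 (not isolated), via diketone 10 (not isolated)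
Conditions: Me2CuLi (from MeLi, CuBr·SMe2), Et2O, −78 → −30 °C; 7, −78 → 0 °C; then NaOMe, MeOH, rt → 60 °C
Reagents that add atoms: lithium dimethylcuprate Me2CuLi, [Li+].C[Cu-]C
Why: The cuprate adds anti to the γ-silyloxy group (sets C4), the regiodefined enolate adds to the α-silyl vinyl ketone anti to the new C4 methyl (sets the C5 quaternary centre, methyls cis), and methoxide effects desilylation and aldol condensation (conjugate addition–annulation, a Robinson annulation with the Stork–Ganem reagent).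

Step 6
Reactants: 11 (4aR,5R,6R)-6-(tert-butyldimethylsilyloxy)-4a,5-dimethyl-4,4a,5,6,7,8-hexahydronaphthalen-2(3H)-one
Product: 14 3α-(tert-butyldimethylsilyloxy)eremophila-9,11-dien-8-one (7α-isopropenyl), via lithium dienolate 12 (not isolated), via iodanyl enolonium 13 (not isolated)
Conditions: LiN(SiMe3)2, THF, −78 °C; PhI(OH)OTs, −78 °C; (CH2=C(CH3))2Zn (from CH2=C(CH3)MgBr and ZnCl2, 3 equiv), −78 → −20 °C
Reagents that add atoms: diisopropenylzinc (CH2=C(CH3))2Zn, C=C(C)[Zn]C(C)=C
Why: Proposed new method: the kinetic α′-lithium dienolate is oxidised by PhI(OH)OTs to an O-bound trivalent-iodine enolate whose C7 is electrophilic (enolonium), and the alkenylzinc transfers isopropenyl to C7 with loss of PhI, attacking anti to the axial C5 methyl to give the pseudo-equatorial 7α epimer (also the thermodynamic one); the closest known reaction is the Koser-reagent-mediated oxidative umpolung α-alkylation of ketone lithium enolates with dialkylzincs.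

Step 7
Reactants: 14 3α-(tert-butyldimethylsilyloxy)eremophila-9,11-dien-8-one
Product: 16 3α-(tert-butyldimethylsilyloxy)-9α-hydroxy-10αH-eremophil-11-en-8-one, via lithium enolate 15 (not isolated)
Conditions: Li (2.5 equiv), NH3(l)/THF, t-BuOH (1.0 equiv), −78 °C; isoprene; NH3 removed; THF, −78 °C, 2-(phenylsulfonyl)-3-phenyloxaziridine (1.5 equiv); aq. NH4Cl
Reagents that add atoms: 2-(phenylsulfonyl)-3-phenyloxaziridine, O=S(=O)(c1ccccc1)N1OC1c1ccccc1
Why: Dissolving-metal reduction of the enone protonates C10 axially (trans-decalin) and leaves the regiodefined Δ8 lithium enolate, which the oxaziridine hydroxylates from the α face away from the axial C5 methyl (Davis oxidation), giving the equatorial 9α-ol.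

Step 8
Reactants: 16 3α-(tert-butyldimethylsilyloxy)-9α-hydroxy-10αH-eremophil-11-en-8-one
Product: 17 3α-(tert-butyldimethylsilyloxy)-10αH-eremophil-11-ene-8α,9α-diol
Conditions: LiBH(s-Bu)3 (L-Selectride, 2.5 equiv), THF, −78 °C; aq. NH4Cl
Reagents that add atoms: none
Why: The bulky trialkylborohydride attacks the C8 ketone along the equatorial trajectory and gives the axial 8α-alcohol, cis to the 9α-OH and to the 7α-isopropenyl group (axial-selective Selectride reduction).

Step 9
Reactants: 17 3α-(tert-butyldimethylsilyloxy)-10αH-eremophil-11-ene-8α,9α-diol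
Product: 19 8α,9α-(isopropylidenedioxy)-10αH-eremophil-11-en-3α-ol, via triol 18 (not isolated)
Conditions: CSA, MeOH, rt; evaporate; 2,2-dimethoxypropane, acetone, rt
Reagents that add atoms: 2,2-dimethoxypropane, COC(C)(C)OC
Why: Acidic methanolysis removes the silyl ether and acid-catalysed acetalisation then engages only the cis-vicinal 8,9-diol, leaving the equatorial 3α-OH free.

Step 10
Reactants: 20 (R)-pent-1-yn-3-ol; 21 angelic acid
Product: 23 (R)-pent-1-yn-3-yl angelate, via angeloyl trichlorobenzoyl anhydride 22 (not isolated)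
Conditions: 2,4,6-Cl3C6H2COCl, Et3N, toluene, rt; then 20, toluene, 75 °C (no DMAP)
Reagents that add atoms: none
Why: Yamaguchi-type mixed-anhydride esterification without a nucleophilic catalyst transfers the angeloyl group without Z to E isomerisation; the carbinol centre is not involved.

Step 11
Reactants: 23 (R)-pent-1-yn-3-yl angelate
Product: 25 (R)-4-(angeloyloxy)hex-2-ynoic acid, via lithium acetylide 24 (not isolated)
Conditions: LiN(SiMe3)2, THF, −78 °C; CO2 (g); 1 M HCl
Reagents that add atoms: carbon dioxide, O=C=O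
Why: The amide base removes only the terminal alkyne proton at −78 °C and the acetylide is carboxylated by CO2 (acetylide carboxylation).

Step 12
Reactants: 19 8α,9α-(isopropylidenedioxy)-10αH-eremophil-11-en-3α-ol; 25 (R)-4-(angeloyloxy)hex-2-ynoic acid
Product: 26 3α-{[(4R)-4-(angeloyloxy)hex-2-ynoyl]oxy}-8α,9α-(isopropylidenedioxy)-10αH-eremophil-11-ene
Conditions: DCC, DMAP (cat.), CH2Cl2, 0 °C
Reagents that add atoms: none
Why: Steglich esterification of the only free hydroxyl (equatorial 3α-OH) with retention at C3; the linear ynoate cannot isomerise or lactonise.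

Step 13
Reactants: 26 3α-{[(4R)-4-(angeloyloxy)hex-2-ynoyl]oxy}-8α,9α-(isopropylidenedioxy)-10αH-eremophil-11-ene
Product: 27 3α-{[(2Z,4R)-4-(angeloyloxy)hex-2-enoyl]oxy}-8α,9α-(isopropylidenedioxy)-10αH-eremophil-11-ene
Conditions: H2 (1 atm), Pd/CaCO3 poisoned with Pb(OAc)2 (Lindlar catalyst), quinoline, EtOAc, rt, stopped at 1 equiv H2
Reagents that add atoms: none
Why: Lindlar syn-semihydrogenation of the ynoate gives the Z-enoate, while the poisoned catalyst leaves the 1,1-disubstituted isopropenyl and the trisubstituted angelate alkenes.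

Step 14
Reactants: 27 3α-{[(2Z,4R)-4-(angeloyloxy)hex-2-enoyl]oxy}-8α,9α-(isopropylidenedioxy)-10αH-eremophil-11-ene
Product: 28 3α-{[(2Z,4R)-4-(angeloyloxy)hex-2-enoyl]oxy}-10αH-eremophil-11-ene-8α,9α-diol (CNP0382739.1)
Conditions: AcOH/H2O 4:1, 40 °C
Reagents that add atoms: none
Why: Mild aqueous acid hydrolyses the isopropylidene acetal; both esters and the Z-enoate (its γ-oxygen is acylated, so no lactonisation) are stable to it.

## Compound list

1 | 3-ethoxy-2-methylcyclohex-2-en-1-one | CCOC1=C(C)C(=O)CCC1 | starting material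
2 | rac-6-acetoxy-3-ethoxy-2-methylcyclohex-2-en-1-one | CCOC1=C(C)C(=O)C(OC(C)=O)CC1 | intermediate
3 | (R)-3-ethoxy-6-hydroxy-2-methylcyclohex-2-en-1-one | CCOC1=C(C)C(=O)[C@H](O)CC1 | intermediate
4 | (R)-6-(tert-butyldimethylsilyloxy)-3-ethoxy-2-methylcyclohex-2-en-1-one | CCOC1=C(C)C(=O)[C@H](O[Si](C)(C)C(C)(C)C)CC1 | intermediate
5 | (6R)-6-(tert-butyldimethylsilyloxy)-3-ethoxy-2-methylcyclohex-2-en-1-ol (both C1 epimers) | CCOC1=C(C)C(O)[C@H](O[Si](C)(C)C(C)(C)C)CC1 | intermediate
6 | (R)-4-(tert-butyldimethylsilyloxy)-2-methylcyclohex-2-en-1-one | O=C1C(C)=C[C@H](O[Si](C)(C)C(C)(C)C)CC1 | intermediate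
7 | 3-(trimethylsilyl)but-3-en-2-one | C=C([Si](C)(C)C)C(C)=O | starting material
8 | lithium (3R,4R)-4-(tert-butyldimethylsilyloxy)-2,3-dimethylcyclohex-1-en-1-olate | [Li+].[O-]C1=C(C)[C@@H](C)[C@H](O[Si](C)(C)C(C)(C)C)CC1 | intermediate
9 | (2R,3R,4R)-4-(tert-butyldimethylsilyloxy)-2,3-dimethyl-2-[3-oxo-2-(trimethylsilyl)butyl]cyclohexan-1-one (mixture at the silyl-bearing carbon) | CC(=O)C([Si](C)(C)C)C[C@]1(C)[C@@H](C)[C@H](O[Si](C)(C)C(C)(C)C)CCC1=O | intermediate
10 | (2R,3R,4R)-4-(tert-butyldimethylsilyloxy)-2,3-dimethyl-2-(3-oxobutyl)cyclohexan-1-one | CC(=O)CC[C@]1(C)[C@@H](C)[C@H](O[Si](C)(C)C(C)(C)C)CCC1=O | intermediate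
11 | (4aR,5R,6R)-6-(tert-butyldimethylsilyloxy)-4a,5-dimethyl-4,4a,5,6,7,8-hexahydronaphthalen-2(3H)-one (3α-OTBS, 4β-Me, 5β-Me, Δ9-8-one) | C1C[C@]2(C)[C@@H](C)[C@H](O[Si](C)(C)C(C)(C)C)CCC2=CC1=O | intermediate
12 | lithium cross-conjugated (C7=C8, C9=C10) dienolate of 11 | [Li+].[O-]C1=CC[C@]2(C)[C@@H](C)[C@H](O[Si](C)(C)C(C)(C)C)CCC2=C1 | intermediate
13 | O-[phenyl(tosyloxy)-λ3-iodanyl] dienolate of 11 (enolonium species) | Cc1ccc(cc1)S(=O)(=O)OI(c1ccccc1)OC1=CC[C@]2(C)[C@@H](C)[C@H](O[Si](C)(C)C(C)(C)C)CCC2=C1 | intermediate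
14 | 3α-(tert-butyldimethylsilyloxy)eremophila-9,11-dien-8-one, (3S,4aR,5R,6R)-6-(TBSO)-4a,5-dimethyl-3-(prop-1-en-2-yl)-4,4a,5,6,7,8-hexahydronaphthalen-2(3H)-one | C=C(C)[C@@H]1C[C@]2(C)[C@@H](C)[C@H](O[Si](C)(C)C(C)(C)C)CCC2=CC1=O | intermediate
15 | lithium Δ8-enolate of 3α-(tert-butyldimethylsilyloxy)-10αH-eremophil-11-en-8-one | C=C(C)[C@@H]1C[C@]2(C)[C@@H](C)[C@H](O[Si](C)(C)C(C)(C)C)CC[C@H]2C=C1[O-].[Li+] | intermediate
16 | 3α-(tert-butyldimethylsilyloxy)-9α-hydroxy-10αH-eremophil-11-en-8-one | C=C(C)[C@@H]1C[C@]2(C)[C@@H](C)[C@H](O[Si](C)(C)C(C)(C)C)CC[C@H]2[C@H](O)C1=O | intermediate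
17 | 3α-(tert-butyldimethylsilyloxy)-10αH-eremophil-11-ene-8α,9α-diol | C=C(C)[C@@H]1C[C@]2(C)[C@@H](C)[C@H](O[Si](C)(C)C(C)(C)C)CC[C@H]2[C@H](O)[C@@H]1O | intermediate
18 | 10αH-eremophil-11-ene-3α,8α,9α-triol | C=C(C)[C@@H]1C[C@]2(C)[C@@H](C)[C@H](O)CC[C@H]2[C@H](O)[C@@H]1O | intermediate
19 | 8α,9α-(isopropylidenedioxy)-10αH-eremophil-11-en-3α-ol | C=C(C)[C@@H]1C[C@]2(C)[C@@H](C)[C@H](O)CC[C@H]2[C@@H]3OC(C)(C)O[C@H]13 | intermediate
20 | (R)-pent-1-yn-3-ol | C#C[C@@H](CC)O | starting material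
21 | angelic acid, (Z)-2-methylbut-2-enoic acid | C/C=C(/C)C(=O)O | starting material
22 | angelic 2,4,6-trichlorobenzoic anhydride | C/C=C(/C)C(=O)OC(=O)c1c(Cl)cc(Cl)cc1Cl | intermediate
23 | (R)-pent-1-yn-3-yl angelate | C#C[C@@H](CC)OC(=O)/C(C)=C\C | intermediate
24 | lithium acetylide of 23 | [Li+].[C-]#C[C@@H](CC)OC(=O)/C(C)=C\C | intermediate
25 | (R)-4-(angeloyloxy)hex-2-ynoic acid | OC(=O)C#C[C@@H](CC)OC(=O)/C(C)=C\C | intermediate
26 | 3α-{[(4R)-4-(angeloyloxy)hex-2-ynoyl]oxy}-8α,9α-(isopropylidenedioxy)-10αH-eremophil-11-ene | C=C(C)[C@@H]1C[C@]2(C)[C@@H](C)[C@H](OC(=O)C#C[C@@H](CC)OC(=O)/C(C)=C\C)CC[C@H]2[C@@H]3OC(C)(C)O[C@H]13 | intermediate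
27 | 3α-{[(2Z,4R)-4-(angeloyloxy)hex-2-enoyl]oxy}-8α,9α-(isopropylidenedioxy)-10αH-eremophil-11-ene | C=C(C)[C@@H]1C[C@]2(C)[C@@H](C)[C@H](OC(=O)/C=C\[C@@H](CC)OC(=O)/C(C)=C\C)CC[C@H]2[C@@H]3OC(C)(C)O[C@H]13 | intermediate
28 | CNP0382739.1, 3α-{[(2Z,4R)-4-(angeloyloxy)hex-2-enoyl]oxy}-10αH-eremophil-11-ene-8α,9α-diol, (3R,4R,5R,7S,8R,9S,10R) | C=C(C)[C@@H]1C[C@]2(C)[C@@H](C)[C@H](OC(=O)/C=C\[C@@H](CC)OC(=O)/C(C)=C\C)CC[C@H]2[C@H](O)[C@@H]1O | target

## Step count and risks

Total step count: 14 (steps 1–14). Longest linear sequence: 12 (steps 1–9, then 12–14); the side-chain acid takes 2 steps (10, 11).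

The three steps most likely to fail:

**Step 6** (oxidative isopropenylation, untested for alkenylzincs and for a dienolate; α′-tosyloxylation or zinc homocoupling may win). The fallback sets out from 11 and uses an α-halo ketone as the enolonium equivalent. LiN(i-Pr)2 then Me3SiCl gives the trimethylsilyl dienol ether F1. N-Bromosuccinimide (THF, −78 °C) converts it into the 7-bromo enone F2. F2 is treated with B-isopropenyl-9-BBN and potassium 2,6-di-tert-butylphenoxide (THF, 0 °C): the bromo-enolate binds boron, isopropenyl shifts from boron to C7 with loss of bromide, and protonolysis gives 14, where the route is rejoined.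

**Step 7** (the α-isopropenyl ketone may slip into conjugation to the isopropylidene enone under the basic enolate conditions, or the enolate may add to the sulfonimine by-product). The fallback sets out from 11 and postpones the isopropenyl group until after the ring fusion and C9 oxygen are in place. Li/NH3 reduction with trapping by t-BuMe2SiOTf/Et3N gives the Δ8 silyl enol ether F3. Dimethyldioxirane epoxidation with silyl migration (Rubottom oxidation) gives the 9α-silyloxy ketone F4. The oxidative isopropenylation of step 6, applied to the kinetic C7 enolate of F4, gives the 7α-isopropenyl ketone F5. LiBH(s-Bu)3 gives the 8α-alcohol F6, and Bu4NF removes both silyl groups to give 18, which is taken on with 2,2-dimethoxypropane as in step 9.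

**Step 5** (facial selectivity and efficiency of the enolate Michael addition that creates the C5 quaternary centre). The fallback sets out from 6 and replaces the basic enolate / α-silyl enone pair by an acid-mediated Mukaiyama–Michael reaction. Me2CuLi followed by Me3SiCl/Et3N gives the trimethylsilyl enol ether F7, which adds to but-3-en-2-one under BF3·OEt2 (CH2Cl2, −78 °C) to give diketone 10. NaOMe/MeOH then closes ring B to 11 as in step 5.

## Further compounds

F1 | step 6 | 8-(trimethylsilyloxy)-3α-(tert-butyldimethylsilyloxy)-4β,5β-dimethyl-octalin-7,9-diene (α′-trimethylsilyl dienol ether of 11) | C[Si](C)(C)OC1=CC[C@]2(C)[C@@H](C)[C@H](O[Si](C)(C)C(C)(C)C)CCC2=C1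
F2 | step 6 | 7-bromo-3α-(tert-butyldimethylsilyloxy)-4β,5β-dimethyl-Δ9-octalin-8-one (both C7 epimers) | BrC1C[C@]2(C)[C@@H](C)[C@H](O[Si](C)(C)C(C)(C)C)CCC2=CC1=O
F3 | step 7 | 3α,8-bis(tert-butyldimethylsilyloxy)-4β,5β-dimethyl-10αH-octalin-8-ene (Δ8 silyl enol ether of the trans-decalone) | C1C[C@]2(C)[C@@H](C)[C@H](O[Si](C)(C)C(C)(C)C)CC[C@H]2C=C1O[Si](C)(C)C(C)(C)C
F4 | step 7 | 3α,9α-bis(tert-butyldimethylsilyloxy)-4β,5β-dimethyl-10αH-decalin-8-one | C1C[C@]2(C)[C@@H](C)[C@H](O[Si](C)(C)C(C)(C)C)CC[C@H]2[C@H](O[Si](C)(C)C(C)(C)C)C1=O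
F5 | step 7 | 3α,9α-bis(tert-butyldimethylsilyloxy)-10αH-eremophil-11-en-8-one | C=C(C)[C@@H]1C[C@]2(C)[C@@H](C)[C@H](O[Si](C)(C)C(C)(C)C)CC[C@H]2[C@H](O[Si](C)(C)C(C)(C)C)C1=O
F6 | step 7 | 3α,9α-bis(tert-butyldimethylsilyloxy)-10αH-eremophil-11-en-8α-ol | C=C(C)[C@@H]1C[C@]2(C)[C@@H](C)[C@H](O[Si](C)(C)C(C)(C)C)CC[C@H]2[C@H](O[Si](C)(C)C(C)(C)C)[C@@H]1O
F7 | step 5 | (3R,4R)-4-(tert-butyldimethylsilyloxy)-2,3-dimethyl-1-(trimethylsilyloxy)cyclohex-1-ene | C[Si](C)(C)OC1=C(C)[C@@H](C)[C@H](O[Si](C)(C)C(C)(C)C)CC1
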